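**Retrosynthetic overview**
1. Testudinariol A (C2-symmetric) ⇒ two molecules of hydroxy ketone 12 + the C4 bis-ylide 15 (double Z-selective Wittig, last step).
2. 12 ⇒ keto aldehyde 11 by Me2AlCl carbonyl-ene closure of the cyclopentanol (second ring formed).
3. 11 ⇒ enone aldehyde 10 ⇒ pyranone carbonate 4 + 6-methylhept-5-enal 9 (dual palladium/enamine C–C coupling that sets the two stereocentres joining the rings).
4. 4 ⇒ furfuryl alcohol 1 by Achmatowicz oxidative ring expansion (furan → pyranone). This is the first ring formed and supplies every atom of the oxane, with the ketone already on the future alkylidene carbon.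
5. Ring order: oxane (ring expansion) → cyclopentane (ene) → union of the two halves.

Step 4 is written for the ligand enantiomer that gives the (R) pyran carbon; the sense is checked in the first run.

**Route**

Step 1
Reactants: 1 furfuryl alcohol
Product: 3 6-hydroxy-2H-pyran-3(6H)-one (racemic lactol), via (Z)-5-hydroxy-4-oxopent-2-enal 2 (not isolated)
Conditions: mCPBA (1.1 equiv), CH2Cl2, 0 °C to rt
Reagents that add atoms: mCPBA (3-chloroperbenzoic acid), O=C(OO)c1cccc(Cl)c1
Why: Achmatowicz oxidative ring expansion, in which peracid oxidation of the furan gives the cis-enedione 2 and its primary hydroxyl closes onto the aldehyde, so the five-membered furan becomes the six-membered pyranone; the lactol carbon is racemic and is reset in step 4.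

Step 2
Reactants: 3 6-hydroxy-2H-pyran-3(6H)-one
Product: 4 tert-butyl (5-oxo-5,6-dihydro-2H-pyran-2-yl) carbonate (racemic)
Conditions: Boc2O (1.2 equiv), DMAP (5 mol %), CH2Cl2, −78 °C to −30 °C
Reagents that add atoms: di-tert-butyl dicarbonate, CC(C)(C)OC(=O)OC(=O)OC(C)(C)C
Why: Routine DMAP-catalysed acylation of the anomeric hydroxyl, which installs the carbonate leaving group needed for ionisation in step 4; no stereocentre of consequence.

Step 3
Reactants: 5 2-(2-bromoethyl)-1,3-dioxolane; 6 1-bromo-3-methylbut-2-ene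
Product: 9 6-methylhept-5-enal, via Grignard reagent 7 (not isolated), via dioxolane acetal 8 (not isolated)
Conditions: Mg turnings, THF, 25–30 °C; then 6, Li2CuCl4 (3 mol %), −10 °C to rt; then 2 M HCl, THF, rt
Reagents that add atoms: water, O
Why: Copper-catalysed Grignard coupling with the allylic bromide at its unhindered CH2 terminus, followed by acid hydrolysis of the acetal; no stereocentre.

Step 4
Reactants: 4 tert-butyl (5-oxo-5,6-dihydro-2H-pyran-2-yl) carbonate (1.0 equiv); 9 6-methylhept-5-enal (1.5 equiv, added slowly)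
Product: 10 (2R)-6-methyl-2-[(2R)-5-oxo-5,6-dihydro-2H-pyran-2-yl]hept-5-enal
Conditions: Pd2(dba)3·CHCl3 (2.5 mol %), DACH-phenyl Trost ligand (7.5 mol %, enantiomer giving the (R) pyran carbon), (S)-α,α-diphenylprolinol trimethylsilyl ether (20 mol %), THF, 0 °C
Reagents that add atoms: none
Why: Proposed new method: a dual-catalytic C-glycosylation in which zerovalent palladium with the chiral ligand ionises racemic 4 (loss of CO2 and tert-butoxide) to a π-allyl palladium complex whose two faces interconvert through the O-bound oxidopyrylium-type palladium enolate (dynamic kinetic asymmetric transformation), while the (S)-amine converts 9 into its E-enamine, which attacks the oxygen-bearing allyl terminus anti to palladium from its unshielded face, so the ligand sets the (R) pyran carbon, the amine sets the (R) α-carbon and iminium hydrolysis releases 10; the closest known reaction types are palladium/enamine α-allylation of aldehydes with simple allyl esters, stereodivergent iridium/amine α-allylation, and Tsuji–Trost glycosylation of pyranone carbonates with oxygen nucleophiles.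

Step 5
Reactants: 10 (2R)-6-methyl-2-[(2R)-5-oxo-5,6-dihydro-2H-pyran-2-yl]hept-5-enal
Product: 11 (2R)-6-methyl-2-[(2R)-5-oxooxan-2-yl]hept-5-enal
Conditions: H2 (1 atm), Pd/C (5% Pd on carbon), EtOAc, 0 °C, stopped after 1.0 equiv uptake; used at once
Reagents that add atoms: none
Why: Chemoselective heterogeneous hydrogenation, the conjugated cis-disubstituted enone C=C being reduced far faster than the trisubstituted alkene or the aldehyde, under neutral conditions that leave both stereocentres untouched.

Step 6
Reactants: 11 (2R)-6-methyl-2-[(2R)-5-oxooxan-2-yl]hept-5-enal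
Product: 12 (6R)-6-[(1S,2S,3R)-2-hydroxy-3-(prop-1-en-2-yl)cyclopentyl]oxan-3-one
Conditions: Me2AlCl (2.5 equiv), CH2Cl2, −78 °C; 1 M HCl work-up
Reagents that add atoms: none
Why: Lewis-acid-promoted intramolecular carbonyl-ene cyclisation through a chair-like bicyclic transition state with the oxanyl group pseudo-equatorial, which places the new hydroxyl trans to the oxanyl group and cis to the new isopropenyl group, both new stereocentres being set by the existing α-carbon (the same closure is precedented for this cyclopentanol triad); the ketone has no reachable ene geometry.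

Step 7
Reactants: 13 1,4-dibromobutane
Product: 14 butane-1,4-diylbis(triphenylphosphonium) dibromide
Conditions: PPh3 (2.1 equiv), DMF, 150 °C
Reagents that add atoms: triphenylphosphine, c1ccc(cc1)P(c1ccccc1)c1ccccc1
Why: Double SN2 quaternisation of a primary dibromide; no stereocentre.

Step 8
Reactants: 14 butane-1,4-diylbis(triphenylphosphonium) dibromide (1.0 equiv); 12 (6R)-6-[(1S,2S,3R)-2-hydroxy-3-(prop-1-en-2-yl)cyclopentyl]oxan-3-one (2.1 equiv)
Product: 17 testudinariol A, via bis-ylide 15 (not isolated), via mono-olefinated ylide 16 (not isolated)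
Conditions: KN(SiMe3)2 (2.05 equiv), THF, 0 °C; then 12, THF/HMPA (10:1), −78 °C to rt
Reagents that add atoms: none
Why: Two-directional Wittig olefination with a non-stabilised ylide under salt-free conditions, where the known preference of α-alkoxy ketones to place the ylide alkyl group cis to the oxygen-bearing carbon gives both Z alkenes; no stereocentre is α to the ketone, and the free secondary hydroxyl is not deprotonated by the ylide.

**Compound list**
1 | furfuryl alcohol (furan-2-ylmethanol) | OCc1ccco1 | starting material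
2 | (Z)-5-hydroxy-4-oxopent-2-enal | O=C/C=C\C(=O)CO | intermediate (not isolated)
3 | 6-hydroxy-2H-pyran-3(6H)-one (racemic) | OC1OCC(=O)C=C1 | intermediate
4 | tert-butyl (5-oxo-5,6-dihydro-2H-pyran-2-yl) carbonate (racemic) | CC(C)(C)OC(=O)OC1OCC(=O)C=C1 | intermediate
5 | 2-(2-bromoethyl)-1,3-dioxolane | BrCCC1OCCO1 | starting material
6 | 1-bromo-3-methylbut-2-ene | CC(C)=CCBr | starting material
7 | [2-(1,3-dioxolan-2-yl)ethyl]magnesium bromide | Br[Mg]CCC1OCCO1 | intermediate (not isolated)
8 | 2-(5-methylhex-4-en-1-yl)-1,3-dioxolane | CC(C)=CCCCC1OCCO1 | intermediate (not isolated)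
9 | 6-methylhept-5-enal | CC(C)=CCCCC=O | intermediate
10 | (2R)-6-methyl-2-[(2R)-5-oxo-5,6-dihydro-2H-pyran-2-yl]hept-5-enal | O=C[C@H](CCC=C(C)C)[C@H]1C=CC(=O)CO1 | intermediate
11 | (2R)-6-methyl-2-[(2R)-5-oxooxan-2-yl]hept-5-enal | O=C[C@H](CCC=C(C)C)[C@H]1CCC(=O)CO1 | intermediate
12 | (6R)-6-[(1S,2S,3R)-2-hydroxy-3-(prop-1-en-2-yl)cyclopentyl]oxan-3-one | C=C(C)[C@H]1CC[C@H]([C@H]2CCC(=O)CO2)[C@H]1O | intermediate
13 | 1,4-dibromobutane | BrCCCCBr | starting material
14 | butane-1,4-diylbis(triphenylphosphonium) dibromide | c1ccccc1[P+](c1ccccc1)(c1ccccc1)CCCC[P+](c1ccccc1)(c1ccccc1)c1ccccc1.[Br-].[Br-] | intermediate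
15 | butane-1,4-diylidenebis(triphenylphosphorane) (bis-ylide) | c1ccccc1P(c1ccccc1)(c1ccccc1)=CCCC=P(c1ccccc1)(c1ccccc1)c1ccccc1 | intermediate (not isolated)
16 | mono-olefinated ylide, Z alkene | C=C(C)[C@H]1CC[C@H]([C@H]2CC/C(=C/CCC=P(c3ccccc3)(c3ccccc3)c3ccccc3)CO2)[C@H]1O | intermediate (not isolated)
17 | testudinariol A (both exocyclic alkenes Z; each half: oxane carbon R, cyclopentane 1S,2S,3R) | C=C(C)[C@H]1CC[C@H]([C@H]2CC/C(=C/CC/C=C3/CC[C@H]([C@H]4CC[C@H](C(=C)C)[C@@H]4O)OC3)CO2)[C@H]1O | target

**Totals**
Total step count: 8. Longest linear sequence: 6 (steps 1, 2, 4, 5, 6, 8).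

**Steps most likely to fail**

Step 4 (the proposed dual catalysis). The enamine may be too slow toward the π-allyl complex, 4 may divert to oxidopyrylium dimers, or control at the pyran carbon may be poor. The fallback uses known auxiliary chemistry, sets out from 9 (with 4) and comes back at 11. Pinnick oxidation of 9 (NaClO2, NaH2PO4, 2-methylbut-2-ene) gives 6-methylhept-5-enoic acid F1. Mixed-anhydride acylation of (S)-4-benzyloxazolidin-2-one (PivCl, Et3N, LiCl) gives (S)-4-benzyl-3-(6-methylhept-5-enoyl)oxazolidin-2-one F2. Its chlorotitanium enolate (TiCl4, iPr2NEt, CH2Cl2, −78 °C) adds to the oxocarbenium ion released from 4 by the excess TiCl4, an established reaction of such enolates with cyclic oxocarbenium ions, to give the enone imide adduct F3. The auxiliary fixes the α-carbon and the minor epimer at the pyran carbon is removed by chromatography. Hydrogenation (H2, Pd/C) gives the saturated keto imide F4. LiBH4 removes the auxiliary and reduces the ketone to the diol (2S)-2-[(2R)-5-hydroxyoxan-2-yl]-6-methylhept-5-en-1-ol F5. Dess–Martin oxidation of both hydroxyls returns 11.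

Step 5 (chemoselective hydrogenation on a labile α-branched aldehyde). Over-reduction of the trisubstituted alkene, allylic C–O hydrogenolysis or epimerisation are possible. The fallback sets out from 10 and comes back at 12, with the order of events reversed. Me2AlCl-promoted ene cyclisation of 10 gives the hydroxy enone (6R)-6-[(1S,2S,3R)-2-hydroxy-3-(prop-1-en-2-yl)cyclopentyl]-2H-pyran-3(6H)-one F6. Conjugate reduction with [(Ph3P)CuH]6 (benzene, wet THF) then gives 12; this hydride leaves the isopropenyl group and the hydroxyl alone.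

Step 8 (double Wittig). The Z preference has been shown for acyclic α-alkoxy ketones, not for an oxan-3-one, and the one-pot two-fold coupling gives no chance to purify after the first olefination. The fallback sets out from 12 and comes back at ylide 16; it is a linear, one-alkene-at-a-time sequence with a differentiated C4 unit. (4-Bromobutoxy)(tert-butyl)dimethylsilane and PPh3 give [4-(tert-butyldimethylsilyloxy)butyl]triphenylphosphonium bromide F7. Its ylide (KN(SiMe3)2, THF/HMPA, −78 °C) olefinates 12 to the Z silyl ether F8, which is freed from E isomer on AgNO3-impregnated silica. Bu4NF gives the primary alcohol F9. I2, PPh3 and imidazole (0 °C) convert only the primary hydroxyl into the iodide F10. PPh3 (MeCN, 80 °C) gives the phosphonium iodide F11. KN(SiMe3)2 then generates ylide 16, which reacts with a second equivalent of 12 to give 17.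

**Further compounds**
F1 | step 4 | 6-methylhept-5-enoic acid | CC(C)=CCCCC(=O)O
F2 | step 4 | (S)-4-benzyl-3-(6-methylhept-5-enoyl)oxazolidin-2-one | CC(C)=CCCCC(=O)N1[C@@H](Cc2ccccc2)COC1=O
F3 | step 4 | (S)-4-benzyl-3-[(2R)-6-methyl-2-[(2R)-5-oxo-5,6-dihydro-2H-pyran-2-yl]hept-5-enoyl]oxazolidin-2-one | O=C(N1[C@@H](Cc2ccccc2)COC1=O)[C@H](CCC=C(C)C)[C@H]3C=CC(=O)CO3
F4 | step 4 | (S)-4-benzyl-3-[(2R)-6-methyl-2-[(2R)-5-oxooxan-2-yl]hept-5-enoyl]oxazolidin-2-one | O=C(N1[C@@H](Cc2ccccc2)COC1=O)[C@H](CCC=C(C)C)[C@H]3CCC(=O)CO3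
F5 | step 4 | (2S)-2-[(2R)-5-hydroxyoxan-2-yl]-6-methylhept-5-en-1-ol (ring carbinol as epimer mixture) | OC[C@H](CCC=C(C)C)[C@H]1CCC(O)CO1
F6 | step 5 | (6R)-6-[(1S,2S,3R)-2-hydroxy-3-(prop-1-en-2-yl)cyclopentyl]-2H-pyran-3(6H)-one | C=C(C)[C@H]1CC[C@H]([C@H]2C=CC(=O)CO2)[C@H]1O
F7 | step 8 | [4-(tert-butyldimethylsilyloxy)butyl]triphenylphosphonium bromide | CC(C)(C)[Si](C)(C)OCCCC[P+](c1ccccc1)(c1ccccc1)c1ccccc1.[Br-]
F8 | step 8 | Z silyl ether from 12 and the ylide of F7 | C=C(C)[C@H]1CC[C@H]([C@H]2CC/C(=C/CCCO[Si](C)(C)C(C)(C)C)CO2)[C@H]1O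
F9 | step 8 | Z primary alcohol | C=C(C)[C@H]1CC[C@H]([C@H]2CC/C(=C/CCCO)CO2)[C@H]1O
F10 | step 8 | Z primary iodide | C=C(C)[C@H]1CC[C@H]([C@H]2CC/C(=C/CCCI)CO2)[C@H]1O
F11 | step 8 | Z phosphonium iodide | C=C(C)[C@H]1CC[C@H]([C@H]2CC/C(=C/CCC[P+](c3ccccc3)(c3ccccc3)c3ccccc3)CO2)[C@H]1O.[I-]
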